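**Retrosynthetic overview**
- Feature: in ring B the edge C3'–C4'(OMe)–C5'(OMe)–C6' is a locally symmetric four-carbon unit, and the other two carbons, C1' (bonded to C2 of pyranone ring C) and C2' (OH), are neighbours. Ring B is therefore cut into a symmetric 2,3-dimethoxydiene and an alkyne carrying the chromone on one carbon and boron (masked OH) on the other.
- Target ⇐ C–B oxidation ⇐ aryl pinacol boronate ⇐ dehydrogenation ⇐ 1,4-cyclohexadienyl boronate ⇐ [4+2] (bonds C2'–C3' and C1'–C6') ⇐ chromon-2-yl alkynyl pinacol boronate + 2,3-dimethoxybuta-1,3-diene.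
- Alkynylboronate ⇐ 2-ethynylchromone ⇐ 2-iodochromone ⇐ C2–H zincation of 3,7,8-trimethoxychromone ⇐ enaminone closure of an ω-methoxy-2-hydroxyacetophenone ⇐ 1,2,3-trimethoxybenzene + methoxyacetic Weinreb amide.
- Ring order: ring A is bought, pyranone ring C is closed in step 3, ring B is closed last in step 7 and aromatised in step 8.

Key step: step 7

Assumption: the target has no stereocentre, so no configuration has to be set; ethynylmagnesium bromide, the Weinreb amide, the isopropoxy pinacol borate and the diene are taken as commercial.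

**Step 1**
Reactants: 1 1,2,3-trimethoxybenzene; 2 N,2-dimethoxy-N-methylacetamide
Product: 5 2-methoxy-1-(2,3,4-trimethoxyphenyl)ethan-1-one, via (2,3,4-trimethoxyphenyl)lithium 3 (not isolated), via lithium hemiaminal adduct 4 (not isolated)
Conditions: n-BuLi (1.1 equiv), TMEDA, THF, 0 °C; then 2, −78 °C → 0 °C; 1 M HCl
Reagents that add atoms: N,2-dimethoxy-N-methylacetamide (2), COCC(=O)N(C)OC
Why: Directed ortho-lithiation can only occur at C4 (equivalent to C6), and the aryllithium adds once to the amide because the chelated tetrahedral adduct persists until the acidic quench (Weinreb ketone synthesis).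

**Step 2**
Reactants: 5 2-methoxy-1-(2,3,4-trimethoxyphenyl)ethan-1-one
Product: 7 1-(2-hydroxy-3,4-dimethoxyphenyl)-2-methoxyethan-1-one, via dichloroboron phenoxide chelate 6 (not isolated)
Conditions: BCl3 (1.1 equiv), CH2Cl2, −78 °C → 0 °C; then H2O
Reagents that add atoms: none
Why: BCl3 bridges the ketone oxygen and the ortho methoxy oxygen in a six-membered chelate, so chloride should remove only that methyl group and leave the other aryl ethers and the aliphatic ether (chelation-controlled selective ortho-demethylation).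

**Step 3**
Reactants: 7 1-(2-hydroxy-3,4-dimethoxyphenyl)-2-methoxyethan-1-one; 8 N,N-dimethylformamide dimethyl acetal
Product: 10 3,7,8-trimethoxy-4H-chromen-4-one, via enaminone 9 (not isolated)
Conditions: 8 (3 equiv), toluene, 100 °C; then AcOH, 80 °C
Reagents that add atoms: N,N-dimethylformamide dimethyl acetal (8), COC(OC)N(C)C
Why: The activated α-methylene condenses with the amide acetal to a β-dimethylamino enone, and the ortho phenol then adds 6-endo-trig and expels dimethylamine to close ring C (enaminone route to chromones).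

**Step 4**
Reactants: 10 3,7,8-trimethoxy-4H-chromen-4-one
Product: 12 2-iodo-3,7,8-trimethoxy-4H-chromen-4-one, via bis(chromon-2-yl)zinc 11 (not isolated)
Conditions: (TMP)2Zn·2MgCl2·2LiCl (0.6 equiv; TMP = 2,2,6,6-tetramethylpiperidide), THF, −30 °C → rt; then I2 (1.3 equiv), 0 °C
Reagents that add atoms: iodine, II
Why: C2–H is the only C–H of the pyranone ring and the most acidic one (between O1 and the C3 methoxy group, β-carbon of the MgCl2-complexed vinylogous ester), so the amide base should give the C2 diorganozinc, which iodine cleaves (directed C–H zincation and iodolysis).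

**Step 5**
Reactants: 12 2-iodo-3,7,8-trimethoxy-4H-chromen-4-one; 13 ethynylmagnesium bromide
Product: 14 2-ethynyl-3,7,8-trimethoxy-4H-chromen-4-one
Conditions: 13 (1.5 equiv), ZnBr2 (1.6 equiv), THF, 0 °C (transmetalation to ethynylzinc bromide); then 12, Pd(PPh3)4 (5 mol %), THF, 0 °C → rt
Reagents that add atoms: ethynylmagnesium bromide (13), C#C[Mg]Br
Why: ZnBr2 converts 13 in the flask into ethynylzinc bromide, which does not attack the C4 carbonyl, and after fast oxidative addition of the vinylogous acyl iodide it transmetalates to palladium and gives the terminal alkyne directly without a silyl group (Negishi alkynylation).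

**Step 6**
Reactants: 14 2-ethynyl-3,7,8-trimethoxy-4H-chromen-4-one; 15 2-isopropoxy-4,4,5,5-tetramethyl-1,3,2-dioxaborolane
Product: 18 3,7,8-trimethoxy-2-[(4,4,5,5-tetramethyl-1,3,2-dioxaborolan-2-yl)ethynyl]-4H-chromen-4-one, via lithium acetylide 16 (not isolated), via lithium isopropoxyborate 17 (not isolated)
Conditions: 15 (1.3 equiv) present, LiN(SiMe3)2 (1.05 equiv), THF, −78 °C; then HCl (1.05 equiv, 2 M in Et2O), −78 °C → rt; filtration, no aqueous work-up
Reagents that add atoms: 2-isopropoxy-4,4,5,5-tetramethyl-1,3,2-dioxaborolane (15), CC(C)OB1OC(C)(C)C(C)(C)O1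
Why: The hindered, non-nucleophilic amide removes the acetylenic proton at −78 °C with the borate already present, so the acetylide is trapped at once as the tetracoordinate borate, from which anhydrous HCl expels isopropanol (lithiation–borylation of a terminal alkyne).

**Step 7**
Reactants: 18 3,7,8-trimethoxy-2-[(4,4,5,5-tetramethyl-1,3,2-dioxaborolan-2-yl)ethynyl]-4H-chromen-4-one; 19 2,3-dimethoxybuta-1,3-diene
Product: 20 2-[4,5-dimethoxy-2-(4,4,5,5-tetramethyl-1,3,2-dioxaborolan-2-yl)cyclohexa-1,4-dien-1-yl]-3,7,8-trimethoxy-4H-chromen-4-one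
Conditions: 19 (5 equiv), BHT (5 mol %), toluene, 130 °C, sealed tube
Reagents that add atoms: 2,3-dimethoxybuta-1,3-diene (19), C=C(OC)C(OC)=C
Why: The reaction is a concerted, thermally allowed [4+2] cycloaddition of normal electron demand, in which the diene HOMO, raised by two methoxy groups, meets the alkyne LUMO, lowered by the chromon-2-yl group (a vinylogous acyl substituent) and by the vacant p orbital on boron, so that C2'–C3' and C1'–C6' form in one event. The closest known reaction type is the Diels–Alder reaction of alkynyl pinacol boronates with 1,3-dienes, which gives 1,4-cyclohexadienyl boronates. Ring B is closed by this intermolecular cycloaddition as a six-membered 1,4-cyclohexadiene, both ring bonds coming from the pericyclic step and none from a separate cyclisation. No stereocentre is formed, because the two new sp3 carbons are CH2 groups. The step needs site selectivity for the alkyne over the chromone C2=C3 bond, which should hold because that bond is tetrasubstituted, bears two oxygen donors and belongs to the pyranone π system; regiochemistry cannot arise because the diene has a twofold axis, and boron ends up on C2' next to C1' because boron and chromone sit on the two carbons of one alkyne. Excess diene and the radical inhibitor should offset thermal loss of the diene.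

**Step 8**
Reactants: 20 2-[4,5-dimethoxy-2-(4,4,5,5-tetramethyl-1,3,2-dioxaborolan-2-yl)cyclohexa-1,4-dien-1-yl]-3,7,8-trimethoxy-4H-chromen-4-one
Product: 21 2-[4,5-dimethoxy-2-(4,4,5,5-tetramethyl-1,3,2-dioxaborolan-2-yl)phenyl]-3,7,8-trimethoxy-4H-chromen-4-one
Conditions: crude 20 after evaporation of excess 19; DDQ (1.1 equiv), toluene, 0 °C → rt
Reagents that add atoms: none
Why: DDQ abstracts hydride from a doubly allylic CH2 of the 1,4-cyclohexadiene and proton loss then gives the benzene ring, driven by aromatisation and leaving the C–B bond untouched (dehydrogenative aromatisation).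

**Step 9**
Reactants: 21 2-[4,5-dimethoxy-2-(4,4,5,5-tetramethyl-1,3,2-dioxaborolan-2-yl)phenyl]-3,7,8-trimethoxy-4H-chromen-4-one
Product: 23 2-(2-hydroxy-4,5-dimethoxyphenyl)-3,7,8-trimethoxy-4H-chromen-4-one, via aryl pinacol borate 22 (not isolated)
Conditions: NaBO3·4H2O (3 equiv), THF/H2O (1:1), rt
Reagents that add atoms: sodium perborate tetrahydrate (NaBO3·4H2O), [Na+].[Na+].O[B-]1(O)OO[B-](O)(O)OO1
Why: Hydroperoxide adds to boron, the aryl group migrates from boron to oxygen at the same ring carbon, and the borate ester hydrolyses to the C2' phenol under nearly neutral conditions that should spare the chromone (oxidation of an arylboronate).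

**Compound list**
1 | 1,2,3-trimethoxybenzene | COc1cccc(OC)c1OC | starting material
2 | N,2-dimethoxy-N-methylacetamide | COCC(=O)N(C)OC | starting material
3 | (2,3,4-trimethoxyphenyl)lithium | [Li]c1ccc(OC)c(OC)c1OC | intermediate (not isolated)
4 | lithium 2-methoxy-1-[methoxy(methyl)amino]-1-(2,3,4-trimethoxyphenyl)ethan-1-olate (racemic) | COCC(O[Li])(N(C)OC)c1ccc(OC)c(OC)c1OC | intermediate (not isolated)
5 | 2-methoxy-1-(2,3,4-trimethoxyphenyl)ethan-1-one | COCC(=O)c1ccc(OC)c(OC)c1OC | intermediate
6 | dichloro[6-(methoxyacetyl)-2,3-dimethoxyphenoxy]borane (carbonyl-chelated) | COCC(=O)c1ccc(OC)c(OC)c1OB(Cl)Cl | intermediate (not isolated)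
7 | 1-(2-hydroxy-3,4-dimethoxyphenyl)-2-methoxyethan-1-one | COCC(=O)c1ccc(OC)c(OC)c1O | intermediate
8 | N,N-dimethylformamide dimethyl acetal | COC(OC)N(C)C | starting material
9 | (Z)-3-(dimethylamino)-1-(2-hydroxy-3,4-dimethoxyphenyl)-2-methoxyprop-2-en-1-one (expected geometry; either isomer should cyclise) | CN(C)/C=C(\OC)C(=O)c1ccc(OC)c(OC)c1O | intermediate (not isolated)
10 | 3,7,8-trimethoxy-4H-chromen-4-one | COc1ccc2c(c1OC)occ(OC)c2=O | intermediate
11 | bis(3,7,8-trimethoxy-4-oxo-4H-chromen-2-yl)zinc | COc1ccc2c(c1OC)oc([Zn]c1oc3c(OC)c(OC)ccc3c(=O)c1OC)c(OC)c2=O | intermediate (not isolated)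
12 | 2-iodo-3,7,8-trimethoxy-4H-chromen-4-one | COc1ccc2c(c1OC)oc(I)c(OC)c2=O | intermediate
13 | ethynylmagnesium bromide | C#C[Mg]Br | starting material
14 | 2-ethynyl-3,7,8-trimethoxy-4H-chromen-4-one | COc1ccc2c(c1OC)oc(C#C)c(OC)c2=O | intermediate
15 | 2-isopropoxy-4,4,5,5-tetramethyl-1,3,2-dioxaborolane | CC(C)OB1OC(C)(C)C(C)(C)O1 | starting material
16 | lithium (3,7,8-trimethoxy-4-oxo-4H-chromen-2-yl)acetylide | [Li]C#Cc1oc2c(OC)c(OC)ccc2c(=O)c1OC | intermediate (not isolated)
17 | lithium isopropoxy(pinacolato)[(3,7,8-trimethoxy-4-oxo-4H-chromen-2-yl)ethynyl]borate | [Li+].CC(C)O[B-]1(C#Cc2oc3c(OC)c(OC)ccc3c(=O)c2OC)OC(C)(C)C(C)(C)O1 | intermediate (not isolated)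
18 | 3,7,8-trimethoxy-2-[(4,4,5,5-tetramethyl-1,3,2-dioxaborolan-2-yl)ethynyl]-4H-chromen-4-one | COc1ccc2c(c1OC)oc(C#CB1OC(C)(C)C(C)(C)O1)c(OC)c2=O | intermediate
19 | 2,3-dimethoxybuta-1,3-diene | C=C(OC)C(OC)=C | starting material
20 | 2-[4,5-dimethoxy-2-(4,4,5,5-tetramethyl-1,3,2-dioxaborolan-2-yl)cyclohexa-1,4-dien-1-yl]-3,7,8-trimethoxy-4H-chromen-4-one | COC1=C(OC)CC(B2OC(C)(C)C(C)(C)O2)=C(C1)c1oc2c(OC)c(OC)ccc2c(=O)c1OC | intermediate
21 | 2-[4,5-dimethoxy-2-(4,4,5,5-tetramethyl-1,3,2-dioxaborolan-2-yl)phenyl]-3,7,8-trimethoxy-4H-chromen-4-one | COc1cc(B2OC(C)(C)C(C)(C)O2)c(-c2oc3c(OC)c(OC)ccc3c(=O)c2OC)cc1OC | intermediate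
22 | 2-{4,5-dimethoxy-2-[(4,4,5,5-tetramethyl-1,3,2-dioxaborolan-2-yl)oxy]phenyl}-3,7,8-trimethoxy-4H-chromen-4-one | COc1cc(OB2OC(C)(C)C(C)(C)O2)c(-c2oc3c(OC)c(OC)ccc3c(=O)c2OC)cc1OC | intermediate (not isolated)
23 | 2-(2-hydroxy-4,5-dimethoxyphenyl)-3,7,8-trimethoxy-4H-chromen-4-one | COc1cc(O)c(-c2oc3c(OC)c(OC)ccc3c(=O)c2OC)cc1OC | target

**Totals**
Total step count: 9. Longest linear sequence: 9 steps (1 → 23).

**Steps most likely to fail**

Step 7 (key Diels–Alder). The cycloaddition may be slower than thermal polymerisation or hydrolysis of the bis-enol-ether diene and protodeboronation of the alkyne, so that ring B does not close. The fallback replaces the cycloaddition by a C2–C1' cross-coupling; it sets out from chromone 10 and returns at target 23. Commercial 2-bromo-4,5-dimethoxyphenol would be benzylated (BnBr, K2CO3, DMF) to 1-(benzyloxy)-2-bromo-4,5-dimethoxybenzene F1. The diorganozinc 11, made from 10 as in step 4, would be coupled with F1 (Pd(OAc)2, SPhos, THF, 50 °C; Negishi coupling) to give 2-[2-(benzyloxy)-4,5-dimethoxyphenyl]-3,7,8-trimethoxy-4H-chromen-4-one F2. Hydrogenolysis (H2, Pd/C, EtOAc) should then give 23.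

Step 6 (borylation). The amide base or the acetylide may attack the chromone (addition at C2, ring opening, oligomerisation), and the electron-poor alkynylboronate may lose boron during isolation. The fallback brings boron in together with the alkyne by cross-coupling, with no carbanion; it sets out from iodide 12 and returns at target 23. Sonogashira coupling of 12 with commercial ethynylboronic acid MIDA ester (PdCl2(PPh3)2, CuI, Et3N, DMF, rt) should give the bench-stable 3,7,8-trimethoxy-2-[(6-methyl-4,8-dioxo-1,3,6,2-dioxazaborocan-2-yl)ethynyl]-4H-chromen-4-one F3. Cycloaddition with diene 19 (MeCN, 130 °C, sealed tube) would give 2-[4,5-dimethoxy-2-(6-methyl-4,8-dioxo-1,3,6,2-dioxazaborocan-2-yl)cyclohexa-1,4-dien-1-yl]-3,7,8-trimethoxy-4H-chromen-4-one F4. DDQ would give 2-[4,5-dimethoxy-2-(6-methyl-4,8-dioxo-1,3,6,2-dioxazaborocan-2-yl)phenyl]-3,7,8-trimethoxy-4H-chromen-4-one F5. Aqueous NaOH in THF followed by H2O2 at 0 °C would open the MIDA cage and oxidise the C–B bond to give 23.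

Step 4 (C2 zincation and iodination). Metalation may occur on the benzo ring (C5–H or C6–H) or remain incomplete, so that iodine is not delivered cleanly to C2. The fallback builds the C2 carbon into ring C instead of using C–H metalation; it sets out from hydroxy ketone 7 and returns at alkyne 14. Kostanecki–Robinson reaction of 7 (Ac2O, NaOAc, 170 °C) should give 3,7,8-trimethoxy-2-methyl-4H-chromen-4-one F6. SeO2 (dioxane, reflux) would oxidise the activated methyl group to 3,7,8-trimethoxy-4-oxo-4H-chromene-2-carbaldehyde F7. Ohira–Bestmann homologation (dimethyl (1-diazo-2-oxopropyl)phosphonate, K2CO3, MeOH, 0 °C) would give 14.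

**Further compounds**
F1 | step 7 | 1-(benzyloxy)-2-bromo-4,5-dimethoxybenzene | COc1cc(Br)c(OCc2ccccc2)cc1OC
F2 | step 7 | 2-[2-(benzyloxy)-4,5-dimethoxyphenyl]-3,7,8-trimethoxy-4H-chromen-4-one | COc1cc(OCc2ccccc2)c(-c2oc3c(OC)c(OC)ccc3c(=O)c2OC)cc1OC
F3 | step 6 | 3,7,8-trimethoxy-2-[(6-methyl-4,8-dioxo-1,3,6,2-dioxazaborocan-2-yl)ethynyl]-4H-chromen-4-one | COc1ccc2c(c1OC)oc(C#C[B-]13OC(=O)C[N+]1(C)CC(=O)O3)c(OC)c2=O
F4 | step 6 | 2-[4,5-dimethoxy-2-(6-methyl-4,8-dioxo-1,3,6,2-dioxazaborocan-2-yl)cyclohexa-1,4-dien-1-yl]-3,7,8-trimethoxy-4H-chromen-4-one | COC1=C(OC)CC([B-]23OC(=O)C[N+]2(C)CC(=O)O3)=C(C1)c1oc2c(OC)c(OC)ccc2c(=O)c1OC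
F5 | step 6 | 2-[4,5-dimethoxy-2-(6-methyl-4,8-dioxo-1,3,6,2-dioxazaborocan-2-yl)phenyl]-3,7,8-trimethoxy-4H-chromen-4-one | COc1cc([B-]23OC(=O)C[N+]2(C)CC(=O)O3)c(-c2oc3c(OC)c(OC)ccc3c(=O)c2OC)cc1OC
F6 | step 4 | 3,7,8-trimethoxy-2-methyl-4H-chromen-4-one | COc1ccc2c(c1OC)oc(C)c(OC)c2=O
F7 | step 4 | 3,7,8-trimethoxy-4-oxo-4H-chromene-2-carbaldehyde | COc1ccc2c(c1OC)oc(C=O)c(OC)c2=O
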